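## Analysis of the target

Psiadiarabicin (16) is a flavone whose 4H-chromen-4-one core carries a hydroxyl at C5 and methoxy groups at C6 and C7 on ring A, no substituent at C3 of ring C, and the aryl ring B at C2. Ring B is oxygenated at four adjacent carbons: methoxy at C2', C4' and C5', a free hydroxyl at C3', and hydrogen only at C6'. There is no stereocenter and the molecule is achiral, so the whole problem is one of regiochemistry. The sensitive parts are three: ring B, which oxidises easily once a para-dihydroxy pattern is exposed; the pyranone, which opens under strongly nucleophilic base; and the C5 hydroxyl, which is hydrogen-bonded to the C4 carbonyl. The difficulty is that seven oxygens must be placed and two of them (O5 and O3') must end as free hydroxyls, while the C3' hydroxyl lies between two methoxy groups and cannot be singled out late on a preformed tetraoxygenated arene. The strategy rests on the pattern of ring B: O2' and O5' are para, O3' and O4' lie between them, and C1' and C6' are neighbours. That is the pattern of a hydroquinone formed when a 3,4-dioxygenated 2-silyloxyfuran adds across a terminal alkyne, so ring B can be built on a 2-ethynylchromone with O3' and O4' already differentiated in the furan.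

## Retrosynthetic reasoning

16 from 15. The two hydroxyls of 16 are traced back to the benzyl ether at O3' and the methyl ether at O5 in 2-[3-(benzyloxy)-2,4,5-trimethoxyphenyl]-5,6,7-trimethoxy-4H-chromen-4-one (15). The O5 methyl group is the only one peri to the C4 carbonyl, so a chelating Lewis acid can remove it selectively, and the same reagent cleaves the benzyl ether. All phenols therefore stay masked until one final operation.

15 from 14. The methyl groups on O2' and O5' are cut, giving the hydroquinone 2-[3-(benzyloxy)-2,5-dihydroxy-4-methoxyphenyl]-5,6,7-trimethoxy-4H-chromen-4-one (14). The two oxygens that must become methoxy are exactly the two that a furan–alkyne benzannulation delivers as hydroxyls, while the oxygen that must stay free is already benzylated. The forward step is a plain double O-methylation.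

14 from 11 and 6. Ring B is cut at C1'–C2' and C5'–C6'. This gives the two-carbon piece 2-ethynyl-5,6,7-trimethoxy-4H-chromen-4-one (11) and the four-carbon piece {[3-(benzyloxy)-4-methoxyfuran-2-yl]oxy}(tert-butyl)dimethylsilane (6), which carries all four oxygens of ring B. Cutting the C2–C1' bond instead would need a finished, differentiated tetraoxygenated arene, which is the hard part of the target. The forward reaction must be a [4+2] addition in the right orientation, followed by opening of the oxygen bridge and aromatisation.

6 from 5 and 4. The Si–O bond and then the O4–CH3 bond are cut, leading through 3-(benzyloxy)-4-methoxyfuran-2(5H)-one (5) to the tetronic acid 3-(benzyloxy)-4-hydroxyfuran-2(5H)-one (4). Forward, 4 is O-methylated at the vinylogous acid oxygen, and 5 is enolised towards C5 and silylated on the lactone oxygen.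

4 from 3, and 3 from 1 and 2. The C3–C4 bond of the furanone is cut (Dieckmann closure), giving ethyl 2-{[2-(benzyloxy)acetyl]oxy}acetate (3). Its ester C–O bond is then cut, giving (benzyloxy)acetyl chloride (1) and ethyl glycolate (2). This places the benzyloxy group on the nucleophilic carbon from the start and uses two cheap two-carbon units.

11 from 10. The alkyne C–H is traced back to a C–Si bond in 5,6,7-trimethoxy-2-[(trimethylsilyl)ethynyl]-4H-chromen-4-one (10). The silyl group protects the alkyne terminus while ring C is made.

10 from 9, and 9 from 7 and 8. The O1–C2 bond of ring C is cut (cyclodehydration), giving the diketone 1-(6-hydroxy-2,3,4-trimethoxyphenyl)-5-(trimethylsilyl)pent-4-yne-1,3-dione (9). The C2–C3 bond (chromone numbering) is then cut by a Claisen disconnection, giving 1-(6-hydroxy-2,3,4-trimethoxyphenyl)ethan-1-one (7) and ethyl 3-(trimethylsilyl)prop-2-ynoate (8). Ketone 7 already holds the full ring A pattern, so ring A needs no regiochemical decision.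

## Alternatives that were turned down

Alternative 1: Ring C is cut at C4–C4a and O1–C2, and ring A is taken from 2,6-dimethoxy-1,4-benzoquinone (A3).
- Forward step: quinone A3 is irradiated with the ynal 2,5,6-trimethoxy-3-(3-oxoprop-1-yn-1-yl)phenyl pivalate (A2). The excited quinone abstracts the formyl hydrogen of A2, the acyl radical couples to a quinone C–H carbon, and K2CO3 then closes ring C by oxa-Michael addition of the new hydroquinone hydroxyl to the ynone. The product is 3-(6-hydroxy-5,7-dimethoxy-4-oxo-4H-chromen-2-yl)-2,5,6-trimethoxyphenyl pivalate (A1).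
- For: A3 is symmetric, so the acylation has no regiochemical question, which is stronger than the electronically controlled orientation of the chosen cycloaddition. The C–H acylation needs no Lewis acid, and rings A and C arrive in one pot.
- Against: A2 presupposes the complete, differentiated ring B, which must be made by a long linear sequence on an arene. The electron-rich arene of A2 can quench the excited quinone by electron transfer, and the quinone can add photochemically to the alkyne. A1 also has the ring A pattern reversed (hydroxyl at C6, methoxy at C5), so O6 methylation, O5 demethylation and pivalate removal still follow.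
- Comparison: the chosen strategy spends its key step on ring B, the harder ring, and reaches ring A from a ketone that already has the right pattern, whereas A1 still needs three corrections after its key step.

Alternative 2: Ring A is cut at C8–C8a and C4a–C5 and is built on a pyranone.
- Forward step: zerovalent palladium from Pd2(dba)3 couples 2-[3-(benzyloxy)-2,4,5-trimethoxyphenyl]-6-(tributylstannyl)-4H-pyran-4-one (A5) with 4-chloro-2,3-dimethoxycyclobut-2-en-1-one (A6). On heating, the cyclobutenone opens (4π) to a dienylketene, which closes (6π) onto C3 of the pyranone and tautomerises to 2-[3-(benzyloxy)-2,4,5-trimethoxyphenyl]-5-hydroxy-6,7-dimethoxy-4H-chromen-4-one (A4).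
- For: this is the stronger endgame. A4 has O5 free and needs only a hydrogenolysis, and the connectivity fixes the regiochemistry completely, whereas the chosen route needs two steps after the key step, one of them a selective demethylation.
- Against: A5 again needs ring B made in full beforehand, plus a 2-aryl-4-pyranone that must be stannylated at C6. A6 is a labile alpha-chloroketone, and the route uses stoichiometric tin.
- Comparison: the chosen strategy is shorter overall because ring B comes from two two-carbon esters, and its precursors are made by classical chemistry, while A5 and A6 each demand a synthesis of their own.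

Alternative 3: Ring C is cut at O1–C8a, C4–C4a and O1–C2.
- Forward step: CsF releases an aryne from 3,4,5-trimethoxy-2-(trimethylsilyl)phenyl trifluoromethanesulfonate (A9). The carboxylate of 3-[3-(benzyloxy)-2,4,5-trimethoxyphenyl]prop-2-ynoic acid (A8) adds to the aryne carbon remote from the methoxy group, the aryl anion takes the acyl group, and the phenoxide closes onto the ynone. The product is 2-[3-(benzyloxy)-2,4,5-trimethoxyphenyl]-5,6,7-trimethoxy-4H-chromen-4-one (A7). Flavone A7 is the same compound as 15.
- For: three bonds form in one pot and A7 arrives with the full skeleton, the orientation follows the reliable 3-alkoxyaryne rule, and the endgame from A7 is as short as in the chosen route.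
- Against: A8 needs the finished ring B plus a propiolic acid that decarboxylates easily. A9 needs several steps of its own. Protonation of the aryl anion before acyl transfer gives an aryl ester in place of A7, and 5-exo closure gives an aurone.
- Comparison: the route through A7 reaches the same late intermediate but leaves the ring B problem unsolved, which the chosen strategy solves by construction.

Key step: step 8

Assumption: ketone 7 is taken as a purchased compound (it is the ortho-acetyl derivative of 3,4,5-trimethoxyphenol and is sold as such), so ring A needs no step of its own.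

## Route

Step 1
Reactants: 1 (benzyloxy)acetyl chloride; 2 ethyl glycolate
Product: 3 ethyl 2-{[2-(benzyloxy)acetyl]oxy}acetate
Conditions: Et3N, DMAP (cat.), CH2Cl2, 0 °C to rt
Reagents that add atoms: none
Why: O-acylation of a primary alcohol by an acid chloride with amine base and nucleophilic catalysis; no competing functionality is present.

Step 2
Reactants: 3 ethyl 2-{[2-(benzyloxy)acetyl]oxy}acetate
Product: 4 3-(benzyloxy)-4-hydroxyfuran-2(5H)-one
Conditions: LiN(SiMe3)2 (2.2 equiv), THF, −78 to 0 °C; aq. HCl
Reagents that add atoms: none
Why: Dieckmann (intramolecular Claisen) condensation of an O-(alkoxyacetyl)glycolate, a known way to 3-alkoxytetronic acids; the lithium-chelated enolate of the benzyloxyacetate attacks the ethyl ester 5-exo-trig, and the tetronate anion formed is the thermodynamic sink.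

Step 3
Reactants: 4 3-(benzyloxy)-4-hydroxyfuran-2(5H)-one
Product: 5 3-(benzyloxy)-4-methoxyfuran-2(5H)-one
Conditions: Me2SO4, K2CO3, acetone, reflux
Reagents that add atoms: dimethyl sulfate, COS(=O)(=O)OC
Why: O-alkylation of a vinylogous acid with a hard methylating agent; C3 is fully substituted and the 4-methoxybutenolide keeps the lactone conjugation, so the 4-O-methyl ether should dominate.

Step 4
Reactants: 5 3-(benzyloxy)-4-methoxyfuran-2(5H)-one
Product: 6 {[3-(benzyloxy)-4-methoxyfuran-2-yl]oxy}(tert-butyl)dimethylsilane
Conditions: TBSOTf, Et3N, CH2Cl2, 0 °C; used without chromatography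
Reagents that add atoms: tert-butyldimethylsilyl trifluoromethanesulfonate, CC(C)(C)[Si](C)(C)OS(=O)(=O)C(F)(F)F
Why: Soft enolisation of a butenolide to its silyl dienol ether: the silyl triflate activates the lactone carbonyl and the amine removes a C5 proton, giving the aromatic 2-silyloxyfuran as is known for methyl tetronate.

Step 5
Reactants: 7 1-(6-hydroxy-2,3,4-trimethoxyphenyl)ethan-1-one; 8 ethyl 3-(trimethylsilyl)prop-2-ynoate
Product: 9 1-(6-hydroxy-2,3,4-trimethoxyphenyl)-5-(trimethylsilyl)pent-4-yne-1,3-dione
Conditions: LiN(SiMe3)2 (3.3 equiv), THF, −78 to −30 °C; AcOH quench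
Reagents that add atoms: none
Why: Crossed Claisen condensation of the lithium dianion of an o-hydroxyacetophenone with an ester (the direct-acylation form of the Baker–Venkataraman synthesis); the hard lithium enolate attacks the ynoate carbonyl, the silyl group hinders conjugate addition, and deprotonation of the diketone drives the reaction.

Step 6
Reactants: 9 1-(6-hydroxy-2,3,4-trimethoxyphenyl)-5-(trimethylsilyl)pent-4-yne-1,3-dione
Product: 10 5,6,7-trimethoxy-2-[(trimethylsilyl)ethynyl]-4H-chromen-4-one
Conditions: TsOH·H2O (0.1 equiv), 4 Å MS, toluene, 70 °C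
Reagents that add atoms: none
Why: Acid-catalysed cyclodehydration of a 1-(2-hydroxyaryl)-1,3-diketone, the classical chromone closure: the phenol adds 6-exo-trig to the ynone carbonyl and the hemiketal loses water, while the silyl group shields the alkyne terminus from 6-endo-dig attack by the enol oxygen.

Step 7
Reactants: 10 5,6,7-trimethoxy-2-[(trimethylsilyl)ethynyl]-4H-chromen-4-one
Product: 11 2-ethynyl-5,6,7-trimethoxy-4H-chromen-4-one
Conditions: Bu4NF (1.1 equiv), AcOH (1.2 equiv), THF, −20 °C
Reagents that add atoms: none
Why: Fluoride-induced protodesilylation of an alkynylsilane; the acetic acid buffer keeps basic species from adding to the electrophilic terminal alkyne or opening the pyranone.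

Step 8
Reactants: 11 2-ethynyl-5,6,7-trimethoxy-4H-chromen-4-one; 6 {[3-(benzyloxy)-4-methoxyfuran-2-yl]oxy}(tert-butyl)dimethylsilane
Product: 14 2-[3-(benzyloxy)-2,5-dihydroxy-4-methoxyphenyl]-5,6,7-trimethoxy-4H-chromen-4-one, via oxa-bridged cycloadduct 12 (not isolated), via hydroquinone mono-TBS ether 13 (not isolated)
Conditions: 6 (2.5 equiv), BHT (cat.), toluene, 110 °C, sealed tube, argon; then Bu4NF, AcOH, THF, 0 °C, degassed work-up
Reagents that add atoms: none
Why: This is a normal-demand Diels–Alder reaction in which the HOMO of furan 6 has its largest coefficient at C5 (vinylogous to the silyloxy group and beta to the 4-methoxy group) and the LUMO of 11 has its largest alkyne coefficient at the terminal carbon, the delta position of the chromone enone, so the C5'–C6' bond leads and the silyloxy carbon joins C1' (C1'–C2'). The 7-oxanorbornadiene ketal 12 should not persist: its bridge C–O bond at C2' ionises with help from the silyloxy oxygen, and loss of the C5' proton gives the aromatic mono-silyl ether 13, which buffered fluoride converts into hydroquinone 14. The closest known reaction type is the Diels–Alder addition and ring opening of 2-silyloxyfurans with acetylenic esters and ketones to give para-hydroquinone derivatives. Here the alkyne is activated only through the C2=C3 bond of the chromone, which is why a higher temperature and an excess of 6 are planned. Ring B is closed by a concerted suprafacial [4+2] cycloaddition that forms both sigma bonds, and the second stage opens the oxygen bridge and closes no ring. The two bridgehead stereocenters of 12 are lost on aromatisation, so 14 has none. The step needs regioselectivity, since the reverse orientation would exchange the benzyloxy and methoxy positions relative to C1', and the matched polarisation of the two partners should secure it. It also needs chemoselectivity for the alkyne over the pyranone C2=C3 bond, which is trisubstituted, carries an oxygen donor and is therefore the poorer dienophile.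

Step 9
Reactants: 14 2-[3-(benzyloxy)-2,5-dihydroxy-4-methoxyphenyl]-5,6,7-trimethoxy-4H-chromen-4-one
Product: 15 2-[3-(benzyloxy)-2,4,5-trimethoxyphenyl]-5,6,7-trimethoxy-4H-chromen-4-one
Conditions: MeI (excess), K2CO3, degassed DMF, rt to 40 °C, argon
Reagents that add atoms: iodomethane, CI
Why: Williamson ether synthesis on both phenoxides; every other oxygen is already capped, and exclusion of air prevents oxidation of the hydroquinone to the quinone.

Step 10
Reactants: 15 2-[3-(benzyloxy)-2,4,5-trimethoxyphenyl]-5,6,7-trimethoxy-4H-chromen-4-one
Product: 16 psiadiarabicin, 5-hydroxy-2-(3-hydroxy-2,4,5-trimethoxyphenyl)-6,7-dimethoxy-4H-chromen-4-one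
Conditions: BCl3 (5 equiv), C6HMe5 (3 equiv), CH2Cl2, −78 to 0 °C; H2O
Reagents that add atoms: none
Why: Lewis-acid ether cleavage: BCl3 removes the benzyl group at low temperature with pentamethylbenzene as cation trap, and on warming cleaves the C5 methyl ether selectively because boron chelates between O5 and the C4 carbonyl, an assistance the other methyl ethers lack.

## Compound list

1 | (benzyloxy)acetyl chloride | ClC(=O)COCc1ccccc1 | starting material
2 | ethyl glycolate (ethyl 2-hydroxyacetate) | CCOC(=O)CO | starting material
3 | ethyl 2-{[2-(benzyloxy)acetyl]oxy}acetate | CCOC(=O)COC(=O)COCc1ccccc1 | intermediate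
4 | 3-(benzyloxy)-4-hydroxyfuran-2(5H)-one | OC1=C(OCc2ccccc2)C(=O)OC1 | intermediate
5 | 3-(benzyloxy)-4-methoxyfuran-2(5H)-one | COC1=C(OCc2ccccc2)C(=O)OC1 | intermediate
6 | {[3-(benzyloxy)-4-methoxyfuran-2-yl]oxy}(tert-butyl)dimethylsilane | COc1coc(O[Si](C)(C)C(C)(C)C)c1OCc1ccccc1 | intermediate
7 | 1-(6-hydroxy-2,3,4-trimethoxyphenyl)ethan-1-one | CC(=O)c1c(O)cc(OC)c(OC)c1OC | starting material
8 | ethyl 3-(trimethylsilyl)prop-2-ynoate | CCOC(=O)C#C[Si](C)(C)C | starting material
9 | 1-(6-hydroxy-2,3,4-trimethoxyphenyl)-5-(trimethylsilyl)pent-4-yne-1,3-dione | COc1cc(O)c(C(=O)CC(=O)C#C[Si](C)(C)C)c(OC)c1OC | intermediate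
10 | 5,6,7-trimethoxy-2-[(trimethylsilyl)ethynyl]-4H-chromen-4-one | COc1cc2oc(C#C[Si](C)(C)C)cc(=O)c2c(OC)c1OC | intermediate
11 | 2-ethynyl-5,6,7-trimethoxy-4H-chromen-4-one | C#Cc1cc(=O)c2c(OC)c(OC)c(OC)cc2o1 | intermediate
12 | 2-[6-(benzyloxy)-1-{[tert-butyl(dimethyl)silyl]oxy}-5-methoxy-7-oxabicyclo[2.2.1]hepta-2,5-dien-2-yl]-5,6,7-trimethoxy-4H-chromen-4-one (racemic; bridgeheads held cis by the oxygen bridge) | COC1=C(OCc2ccccc2)C2(O[Si](C)(C)C(C)(C)C)OC1C=C2c1cc(=O)c2c(OC)c(OC)c(OC)cc2o1 | intermediate (not isolated)
13 | 2-[3-(benzyloxy)-2-{[tert-butyl(dimethyl)silyl]oxy}-5-hydroxy-4-methoxyphenyl]-5,6,7-trimethoxy-4H-chromen-4-one | COc1cc2oc(-c3cc(O)c(OC)c(OCc4ccccc4)c3O[Si](C)(C)C(C)(C)C)cc(=O)c2c(OC)c1OC | intermediate (not isolated)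
14 | 2-[3-(benzyloxy)-2,5-dihydroxy-4-methoxyphenyl]-5,6,7-trimethoxy-4H-chromen-4-one | COc1cc2oc(-c3cc(O)c(OC)c(OCc4ccccc4)c3O)cc(=O)c2c(OC)c1OC | intermediate
15 | 2-[3-(benzyloxy)-2,4,5-trimethoxyphenyl]-5,6,7-trimethoxy-4H-chromen-4-one | COc1cc2oc(-c3cc(OC)c(OC)c(OCc4ccccc4)c3OC)cc(=O)c2c(OC)c1OC | intermediate
16 | psiadiarabicin, 5-hydroxy-2-(3-hydroxy-2,4,5-trimethoxyphenyl)-6,7-dimethoxy-4H-chromen-4-one | COc1cc(-c2cc(=O)c3c(O)c(OC)c(OC)cc3o2)c(OC)c(O)c1OC | target

## Step count and least certain steps

Total step count: 10. Longest linear sequence: 7 steps (1, 2, 3, 4, 8, 9, 10). The alkyne branch (5, 6, 7) joins at step 8.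

Step 8 (key step).
- Risk: the alkyne is activated only vinylogously, so the cycloaddition may be slower than thermal loss of the furan through desilylation or migration of silicon from oxygen to carbon. Open-chain conjugate addition of the furan C5 to the alkyne without ring closure, and erosion of the orientation, are further ways to fail.
- Fallback: it sets out from 6 and 7 and comes back at 15; the alkyne branch is then not needed. Furan 6 is heated with methyl propiolate, an ester-activated dienophile of the class for which this benzannulation is established (toluene, 80 °C, then Bu4NF/AcOH), which should give methyl 3-(benzyloxy)-2,5-dihydroxy-4-methoxybenzoate F1. Double methylation (MeI, K2CO3, DMF) should give methyl 3-(benzyloxy)-2,4,5-trimethoxybenzoate F2. Claisen condensation of F2 with the lithium dianion of 7 (LiN(SiMe3)2, THF) should give 1-[3-(benzyloxy)-2,4,5-trimethoxyphenyl]-3-(6-hydroxy-2,3,4-trimethoxyphenyl)propane-1,3-dione F3. Cyclodehydration of F3 (cat. H2SO4, AcOH) should give 15.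

Step 5.
- Risk: conjugate addition of the enolate to the ynoate may compete with acylation, and the lithium ethoxide released may cleave the alkyne–silicon bond, after which the unprotected ynone would be consumed by further addition.
- Fallback: it sets out from 7 and comes back at 9. The phenol of 7 is esterified with 3-(trimethylsilyl)propiolic acid (DCC, cat. DMAP, CH2Cl2, 0 °C) to give 2-acetyl-3,4,5-trimethoxyphenyl 3-(trimethylsilyl)prop-2-ynoate F4. Baker–Venkataraman rearrangement of F4 (LiN(SiMe3)2, THF, −78 °C) then moves the acyl group to carbon through a six-membered transition state without free alkoxide and should give 9.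

Step 6.
- Risk: ring closure in the wrong sense, by 6-endo-dig attack of the enol oxygen on the alkyne to form a 4-pyranone, or acid-promoted hydration of the ynone.
- Fallback: it sets out from 7 and comes back at 11, bypassing 9 and 10. Claisen condensation of 7 with diethyl oxalate and acid cyclisation (NaOEt, EtOH, then HCl) should give ethyl 5,6,7-trimethoxy-4-oxo-4H-chromene-2-carboxylate F5. Reduction of the activated ester (NaBH4, MeOH, 0 °C) should give 2-(hydroxymethyl)-5,6,7-trimethoxy-4H-chromen-4-one F6. Oxidation (MnO2, CH2Cl2) should give 5,6,7-trimethoxy-4-oxo-4H-chromene-2-carbaldehyde F7. Seyferth–Gilbert homologation of F7 with dimethyl (1-diazo-2-oxopropyl)phosphonate (K2CO3, MeOH, 0 °C) should give 11.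

Step 2.
- Risk: deprotonation at the glycolate CH2 instead of the benzyloxyacetyl CH2, followed by a 1,2-acyl shift (Chan rearrangement) in place of ring closure.
- Fallback: it sets out from 1 and 2 and comes back at 4. Methanolysis of 1 (MeOH, pyridine) gives methyl 2-(benzyloxy)acetate F8, and silylation of 2 (TBSCl, imidazole) gives ethyl 2-{[tert-butyl(dimethyl)silyl]oxy}acetate F9. Crossed Claisen condensation of the lithium enolate of F8 (LiN(i-Pr)2, THF, −78 °C) with F9 should give methyl 2-(benzyloxy)-4-{[tert-butyl(dimethyl)silyl]oxy}-3-oxobutanoate F10, in which no O-acyl glycolate is present and the acyl shift is impossible. Desilylation of F10 (aq. HF, MeCN) with spontaneous lactonisation should give 4.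

Step 10.
- Risk: over-dealkylation, that is loss of a second methyl group next to a boron-bound phenoxide (at O6, O2' or O4'), and C-benzylation of the electron-rich rings if the cation trap is outrun.
- Fallback: it sets out from 15 and comes back at 16. Hydrogenolysis (H2, Pd/C, EtOAc) removes only the benzyl group and should give 2-(3-hydroxy-2,4,5-trimethoxyphenyl)-5,6,7-trimethoxy-4H-chromen-4-one F11. Chelation-controlled demethylation of F11 with AlCl3 in MeCN at rt should then cleave only the C5 ether and give 16.

## Further compounds

F1 | step 8 | methyl 3-(benzyloxy)-2,5-dihydroxy-4-methoxybenzoate | COC(=O)c1cc(O)c(OC)c(OCc2ccccc2)c1O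
F2 | step 8 | methyl 3-(benzyloxy)-2,4,5-trimethoxybenzoate | COC(=O)c1cc(OC)c(OC)c(OCc2ccccc2)c1OC
F3 | step 8 | 1-[3-(benzyloxy)-2,4,5-trimethoxyphenyl]-3-(6-hydroxy-2,3,4-trimethoxyphenyl)propane-1,3-dione | COc1cc(O)c(C(=O)CC(=O)c2cc(OC)c(OC)c(OCc3ccccc3)c2OC)c(OC)c1OC
F4 | step 5 | 2-acetyl-3,4,5-trimethoxyphenyl 3-(trimethylsilyl)prop-2-ynoate | CC(=O)c1c(OC(=O)C#C[Si](C)(C)C)cc(OC)c(OC)c1OC
F5 | step 6 | ethyl 5,6,7-trimethoxy-4-oxo-4H-chromene-2-carboxylate | CCOC(=O)c1cc(=O)c2c(OC)c(OC)c(OC)cc2o1
F6 | step 6 | 2-(hydroxymethyl)-5,6,7-trimethoxy-4H-chromen-4-one | OCc1cc(=O)c2c(OC)c(OC)c(OC)cc2o1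
F7 | step 6 | 5,6,7-trimethoxy-4-oxo-4H-chromene-2-carbaldehyde | O=Cc1cc(=O)c2c(OC)c(OC)c(OC)cc2o1
F8 | step 2 | methyl 2-(benzyloxy)acetate | COC(=O)COCc1ccccc1
F9 | step 2 | ethyl 2-{[tert-butyl(dimethyl)silyl]oxy}acetate | CCOC(=O)CO[Si](C)(C)C(C)(C)C
F10 | step 2 | methyl 2-(benzyloxy)-4-{[tert-butyl(dimethyl)silyl]oxy}-3-oxobutanoate (racemic) | COC(=O)C(OCc1ccccc1)C(=O)CO[Si](C)(C)C(C)(C)C
F11 | step 10 | 2-(3-hydroxy-2,4,5-trimethoxyphenyl)-5,6,7-trimethoxy-4H-chromen-4-one | COc1cc2oc(-c3cc(OC)c(OC)c(O)c3OC)cc(=O)c2c(OC)c1OC
A1 | alternative 1 | 3-(6-hydroxy-5,7-dimethoxy-4-oxo-4H-chromen-2-yl)-2,5,6-trimethoxyphenyl pivalate | COc1cc2oc(-c3cc(OC)c(OC)c(OC(=O)C(C)(C)C)c3OC)cc(=O)c2c(OC)c1O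
A2 | alternative 1 | 2,5,6-trimethoxy-3-(3-oxoprop-1-yn-1-yl)phenyl pivalate | COc1cc(C#CC=O)c(OC)c(OC(=O)C(C)(C)C)c1OC
A3 | alternative 1 | 2,6-dimethoxy-1,4-benzoquinone | COC1=CC(=O)C=C(OC)C1=O
A4 | alternative 2 | 2-[3-(benzyloxy)-2,4,5-trimethoxyphenyl]-5-hydroxy-6,7-dimethoxy-4H-chromen-4-one | COc1cc2oc(-c3cc(OC)c(OC)c(OCc4ccccc4)c3OC)cc(=O)c2c(O)c1OC
A5 | alternative 2 | 2-[3-(benzyloxy)-2,4,5-trimethoxyphenyl]-6-(tributylstannyl)-4H-pyran-4-one | CCCC[Sn](CCCC)(CCCC)c1cc(=O)cc(-c2cc(OC)c(OC)c(OCc3ccccc3)c2OC)o1
A6 | alternative 2 | 4-chloro-2,3-dimethoxycyclobut-2-en-1-one (racemic) | COC1=C(OC)C(Cl)C1=O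
A7 | alternative 3 | 2-[3-(benzyloxy)-2,4,5-trimethoxyphenyl]-5,6,7-trimethoxy-4H-chromen-4-one | COc1cc2oc(-c3cc(OC)c(OC)c(OCc4ccccc4)c3OC)cc(=O)c2c(OC)c1OC
A8 | alternative 3 | 3-[3-(benzyloxy)-2,4,5-trimethoxyphenyl]prop-2-ynoic acid | COc1cc(C#CC(=O)O)c(OC)c(OCc2ccccc2)c1OC
A9 | alternative 3 | 3,4,5-trimethoxy-2-(trimethylsilyl)phenyl trifluoromethanesulfonate | COc1cc(OS(=O)(=O)C(F)(F)F)c([Si](C)(C)C)c(OC)c1OC
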